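**Strategy.** Ring A (C1–C5, C10) becomes a Diels–Alder ring once a C1=C2 double bond is added. An intramolecular [4+2] reaction of an acyclic tetraenal then forges C3–C4 and C5–C10 in one operation: rings A and B close together and the contiguous centres C4, C5 and C10 (two quaternary) are relayed from the single auxiliary-set centre C9. The precursor joins an (E)-2-alkyl enal (C4=C5; the formyl group is the latent C4 methyl) through the tether C6–C7=C8–C9 to an (E)-diene (C10=C1–C2=C3). Alkene geometry encodes C4, C5 and C10, and C9 selects the diene face.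

Key step: step 10

Remark (numbering used throughout): C4 is the quaternary ring A carbon that carries the methyl group and the 4-methylpent-3-enyl chain, C3 is its CH2 neighbour in ring A, C5 and C10 are the ring-fusion carbons (C10 with the methyl group), C9 carries the arylmethyl group, and C7=C8 is the ring B alkene.

Remark (assumption): compounds 1, 2, 4, 7, 16 and 17 are taken as commercial. The phenol is carried as its methyl ether and the carboxyl group as an aryl bromide until the last two steps. Work-ups are aqueous.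

Step 1
Reactants: 1 (S)-4-benzyloxazolidin-2-one; 2 3-methylbut-2-enoyl chloride
Product: 3 (S)-4-benzyl-3-(3-methylbut-2-enoyl)oxazolidin-2-one
Conditions: n-BuLi, THF, −78 °C; then 2, −78 → 0 °C
Reagents that add atoms: none
Why: N-acylation of the lithiated Evans oxazolidinone by the acid chloride is the standard entry to such imides, and no stereocentre is formed.

Step 2
Reactants: 3 (S)-4-benzyl-3-(3-methylbut-2-enoyl)oxazolidin-2-one; 4 4-bromo-2-(bromomethyl)-1-methoxybenzene
Product: 6 (S)-4-benzyl-3-[(S)-2-(5-bromo-2-methoxybenzyl)-3-methylbut-3-enoyl]oxazolidin-2-one, via sodium dienolate 5 (not isolated)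
Conditions: NaN(SiMe3)2, THF, −78 °C; then 4, −78 → −40 °C
Reagents that add atoms: none
Why: Evans deconjugative α-alkylation: γ-deprotonation should give the chelated Z(O)-dienolate 5, which is benzylated at the α-carbon on the face opposite the auxiliary benzyl group, so that C9 is set (S here) and the double bond leaves conjugation as the isopropenyl group that later becomes C8.

Step 3
Reactants: 6 (S)-4-benzyl-3-[(S)-2-(5-bromo-2-methoxybenzyl)-3-methylbut-3-enoyl]oxazolidin-2-one; 7 prop-2-en-1-ol
Product: 9 prop-2-en-1-yl (S)-2-(5-bromo-2-methoxybenzyl)-3-methylbut-3-enoate, via bromomagnesium allyloxide 8 (not isolated)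
Conditions: 7, MeMgBr, THF, 0 °C; then 6, CH2Cl2/THF, 0 °C
Reagents that add atoms: none
Why: Evans-type auxiliary exchange by transesterification: the weakly basic magnesium alkoxide 8 attacks the exocyclic imide carbonyl, releases the auxiliary and should leave the C9–H untouched.

Step 4
Reactants: 9 prop-2-en-1-yl (S)-2-(5-bromo-2-methoxybenzyl)-3-methylbut-3-enoate
Product: 10 (S)-3-(5-bromo-2-methoxybenzyl)-4-methyl-3,6-dihydro-2H-pyran-2-one
Conditions: second-generation Grubbs catalyst RuCl2(=CHPh)(H2IMes)(PCy3) (5 mol %), 1,4-benzoquinone (10 mol %), CH2Cl2 (0.005 M), 40 °C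
Reagents that add atoms: none
Why: Ring-closing olefin metathesis between the isopropenyl and the allyl alkene should close the six-membered unsaturated lactone, whose ring fixes the Z geometry of the future C7=C8 bond, with benzoquinone suppressing ruthenium hydride isomerisation into conjugation.

Step 5
Reactants: 10 (S)-3-(5-bromo-2-methoxybenzyl)-4-methyl-3,6-dihydro-2H-pyran-2-one
Product: 11 (3S)-3-(5-bromo-2-methoxybenzyl)-4-methyl-3,6-dihydro-2H-pyran-2-ol (both anomers)
Conditions: i-Bu2AlH (1.1 equiv), CH2Cl2, −78 °C; aq. potassium sodium tartrate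
Reagents that add atoms: none
Why: Low-temperature half-reduction of a lactone by a dialkylaluminium hydride stops at the tetrahedral aluminate and gives the lactol (the new anomeric centre is of no consequence), while the aryl bromide and the alkene are inert.

Step 6
Reactants: 11 (3S)-3-(5-bromo-2-methoxybenzyl)-4-methyl-3,6-dihydro-2H-pyran-2-ol
Product: 12 (2Z,4R)-4-(5-bromo-2-methoxybenzyl)-3-methylhex-2-en-5-yn-1-ol
Conditions: MeC(O)C(N2)P(O)(OMe)2, K2CO3, MeOH, 0 °C → rt
Reagents that add atoms: dimethyl (1-diazo-2-oxopropyl)phosphonate, CC(=O)C(=[N+]=[N-])P(=O)(OC)OC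
Why: Seyferth–Gilbert homologation in its Ohira–Bestmann form should convert the open hydroxy-aldehyde form of the lactol into the terminal alkyne (C10≡C1) under carbonate at 0 °C, mild enough to keep the C9 configuration, and it frees the Z-allylic alcohol at C6.

Step 7
Reactants: 12 (2Z,4R)-4-(5-bromo-2-methoxybenzyl)-3-methylhex-2-en-5-yn-1-ol
Product: 14 (2Z,4R,5E)-4-(5-bromo-2-methoxybenzyl)-3,5-dimethylocta-2,5,7-trien-1-ol, via alkenylalane 13 (not isolated)
Conditions: Me3Al (3 equiv), Cp2ZrCl2 (0.25 equiv), CH2Cl2, 0 °C → rt; then CH2=CHBr, Pd(PPh3)4 (5 mol %), ZnCl2 (0.2 equiv), THF, rt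
Reagents that add atoms: trimethylaluminium, C[Al](C)C; vinyl bromide, C=CBr
Why: Negishi zirconium-catalysed carboalumination adds methyl and aluminium syn across the alkyne (methyl on C10, aluminium on C1), and palladium-catalysed cross-coupling of alkenylalane 13 with vinyl bromide, which adds to zerovalent palladium far faster than the electron-rich aryl bromide, should give the (E)-diene with retention.

Step 8
Reactants: 14 (2Z,4R,5E)-4-(5-bromo-2-methoxybenzyl)-3,5-dimethylocta-2,5,7-trien-1-ol
Product: 15 (2Z,4R,5E)-1-bromo-4-(5-bromo-2-methoxybenzyl)-3,5-dimethylocta-2,5,7-triene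
Conditions: CBr4, PPh3, 2,6-lutidine, CH2Cl2, −20 → 0 °C
Reagents that add atoms: carbon tetrabromide, BrC(Br)(Br)Br
Why: Appel bromination substitutes the primary allylic hydroxyl by SN2 at C6 under neutral, cold conditions and should keep the Z alkene and the diene intact.

Step 9
Reactants: 15 (2Z,4R,5E)-1-bromo-4-(5-bromo-2-methoxybenzyl)-3,5-dimethylocta-2,5,7-triene; 16 5-bromo-2-methylpent-2-ene; 17 3,3-diethoxyprop-1-yne
Product: 22 (2E,5Z,7S,8E)-7-(5-bromo-2-methoxybenzyl)-6,8-dimethyl-2-(4-methylpent-3-en-1-yl)undeca-2,5,8,10-tetraenal, via Grignard reagent 18 (not isolated), via alkylcopper 19 (not isolated), via alkenylcopper 20 (not isolated), via diethyl acetal 21 (not isolated)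
Conditions: 16, Mg, THF, rt; CuBr·SMe2, −40 °C; 17, −40 → −25 °C; then 15, P(OEt)3, −40 → 0 °C; then aq. oxalic acid, THF, rt
Reagents that add atoms: water, O
Why: Normant-type carbocupration: alkylcopper 19 should add syn to the propargylic acetal in the branched sense (alkyl on the acetal-bearing carbon, copper on the terminus), alkenylcopper 20 is then allylated by the primary bromide with retention at the alkenyl carbon (SN2 mode because the γ-carbon is fully substituted), so that C6 ends cis to the pentenyl chain, and mild acid unmasks the (E)-enal.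

Step 10
Reactants: 22 (2E,5Z,7S,8E)-7-(5-bromo-2-methoxybenzyl)-6,8-dimethyl-2-(4-methylpent-3-en-1-yl)undeca-2,5,8,10-tetraenal
Product: 23 (1R,4aR,5S,8aR)-5-(5-bromo-2-methoxybenzyl)-4a,6-dimethyl-1-(4-methylpent-3-en-1-yl)-1,2,4a,5,8,8a-hexahydronaphthalene-1-carbaldehyde
Conditions: Me2AlCl (1.2 equiv), CH2Cl2, −78 → −20 °C
Reagents that add atoms: none
Why: Me2AlCl binds the formyl oxygen and lowers the LUMO of the C4=C5 bond, which adds suprafacially to the s-cis diene C10=C1–C2=C3 in a concerted but asynchronous [4+2] cycloaddition (C5–C10 ahead of C3–C4), the closest known reaction type being the Lewis acid-promoted type 1 intramolecular Diels–Alder reaction of 2-substituted deca-2,7,9-trienals. Ring A is closed by the cycloaddition itself (bonds C3–C4 and C5–C10, new C1=C2 alkene), and ring B closes in the same event as the fused six-membered ring spanned by the four-atom tether C6–C7=C8–C9 through the C5–C10 bond. C4 follows stereospecifically from the E enal geometry (formyl cis to C5–H, pentenyl chain cis to C6), while the trans ring fusion and the C10 methyl cis to the pentenyl chain follow from the E diene (C9 outside, methyl inside) reacting with the aluminium-complexed formyl group endo, the usual trans-selective mode of terminally activated trienes. The absolute sense comes from C9: in the half-chair of the forming ring B its arylmethyl group should sit pseudo-equatorial, anti to the forming C5–C10 bond, with C9–H near the plane of C10=C1, so that the dienophile reaches the diene face that places the arylmethyl group cis to the C10 methyl. The step needs endo and π-facial selectivity, secured by Lewis acid complexation and by the C9 substituent, and chemoselectivity, secured because only the enal alkene is activated and the low temperature excludes the [1,5]-hydrogen shift open to a diene with an inside methyl group.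

Step 11
Reactants: 23 (1R,4aR,5S,8aR)-5-(5-bromo-2-methoxybenzyl)-4a,6-dimethyl-1-(4-methylpent-3-en-1-yl)-1,2,4a,5,8,8a-hexahydronaphthalene-1-carbaldehyde
Product: 25 4-bromo-1-methoxy-2-{[(1S,4aS,5S,8aS)-2,5,8a-trimethyl-5-(4-methylpent-3-en-1-yl)-1,4,4a,5,6,8a-hexahydronaphthalen-1-yl]methyl}benzene, via hydrazone 24 (not isolated)
Conditions: N2H4·H2O, KOH, diethylene glycol, 130 °C then 200 °C, under argon
Reagents that add atoms: none
Why: Wolff–Kishner reduction (Huang-Minlon procedure) through hydrazone 24 should convert the non-enolisable neopentyl formyl group into the C4 methyl group without touching any stereocentre, the alkenes, the aryl ether or the aryl bromide.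

Step 12
Reactants: 25 4-bromo-1-methoxy-2-{[(1S,4aS,5S,8aS)-2,5,8a-trimethyl-5-(4-methylpent-3-en-1-yl)-1,4,4a,5,6,8a-hexahydronaphthalen-1-yl]methyl}benzene
Product: 26 4-bromo-1-methoxy-2-{[(1S,4aS,5R,8aS)-2,5,8a-trimethyl-5-(4-methylpent-3-en-1-yl)-1,4,4a,5,6,7,8,8a-octahydronaphthalen-1-yl]methyl}benzene
Conditions: H2 (1 atm), RhCl(PPh3)3 (10 mol %), benzene/EtOH, rt
Reagents that add atoms: none
Why: Homogeneous hydrogenation with Wilkinson's catalyst is strongly sensitive to alkene substitution, so the cis-disubstituted C1=C2 bond should be saturated while the two trisubstituted alkenes and the aryl bromide remain.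

Step 13
Reactants: 26 4-bromo-1-methoxy-2-{[(1S,4aS,5R,8aS)-2,5,8a-trimethyl-5-(4-methylpent-3-en-1-yl)-1,4,4a,5,6,7,8,8a-octahydronaphthalen-1-yl]methyl}benzene
Product: 28 4-methoxy-3-{[(1S,4aS,5R,8aS)-2,5,8a-trimethyl-5-(4-methylpent-3-en-1-yl)-1,4,4a,5,6,7,8,8a-octahydronaphthalen-1-yl]methyl}benzoic acid, via aryllithium 27 (not isolated)
Conditions: t-BuLi (2.1 equiv), THF, −78 °C; CO2 (g), −78 °C → rt; aq. HCl
Reagents that add atoms: carbon dioxide, O=C=O
Why: Bromine–lithium exchange followed by carboxylation of aryllithium 27 installs the carboxylic acid para to the methoxy group, the exchange at −78 °C being much faster than any allylic deprotonation.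

Step 14
Reactants: 28 4-methoxy-3-{[(1S,4aS,5R,8aS)-2,5,8a-trimethyl-5-(4-methylpent-3-en-1-yl)-1,4,4a,5,6,7,8,8a-octahydronaphthalen-1-yl]methyl}benzoic acid
Product: 29 jaspic acid
Conditions: NaSEt (8 equiv), DMF, 140 °C; then aq. HCl
Reagents that add atoms: none
Why: Thiolate-mediated SN2 demethylation of the aryl methyl ether should free the phenol without the acid that the trisubstituted alkenes would not tolerate, the carboxylate being inert and regenerated as the acid on work-up.

**Compound list**

1 | (S)-4-benzyloxazolidin-2-one | O=C1N[C@@H](Cc2ccccc2)CO1 | starting material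
2 | 3-methylbut-2-enoyl chloride | CC(C)=CC(Cl)=O | starting material
3 | (S)-4-benzyl-3-(3-methylbut-2-enoyl)oxazolidin-2-one | CC(C)=CC(=O)N1[C@@H](Cc2ccccc2)COC1=O | intermediate
4 | 4-bromo-2-(bromomethyl)-1-methoxybenzene | COc1ccc(Br)cc1CBr | starting material
5 | sodium Z(O)-dienolate of 3 | [Na+].[O-]/C(=C\C(C)=C)N1[C@@H](Cc2ccccc2)COC1=O | intermediate (not isolated)
6 | (S)-4-benzyl-3-[(S)-2-(5-bromo-2-methoxybenzyl)-3-methylbut-3-enoyl]oxazolidin-2-one | C=C(C)[C@H](Cc1cc(Br)ccc1OC)C(=O)N1[C@@H](Cc2ccccc2)COC1=O | intermediate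
7 | prop-2-en-1-ol (allyl alcohol) | C=CCO | starting material
8 | bromomagnesium prop-2-en-1-olate | C=CCO[Mg]Br | intermediate (not isolated)
9 | prop-2-en-1-yl (S)-2-(5-bromo-2-methoxybenzyl)-3-methylbut-3-enoate | C=C(C)[C@H](Cc1cc(Br)ccc1OC)C(=O)OCC=C | intermediate
10 | (S)-3-(5-bromo-2-methoxybenzyl)-4-methyl-3,6-dihydro-2H-pyran-2-one | CC1=CCOC(=O)[C@H]1Cc2cc(Br)ccc2OC | intermediate
11 | (3S)-3-(5-bromo-2-methoxybenzyl)-4-methyl-3,6-dihydro-2H-pyran-2-ol (both anomers) | CC1=CCOC(O)[C@H]1Cc2cc(Br)ccc2OC | intermediate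
12 | (2Z,4R)-4-(5-bromo-2-methoxybenzyl)-3-methylhex-2-en-5-yn-1-ol | C#C[C@@H](Cc1cc(Br)ccc1OC)/C(C)=C\CO | intermediate
13 | (E)-alkenyl(dimethyl)alane from 12: aluminium on C1 cis to the new C10 methyl, hydroxyl as its dimethylaluminium alkoxide | C[Al](C)/C=C(C)/[C@@H](Cc1cc(Br)ccc1OC)/C(C)=C\CO[Al](C)C | intermediate (not isolated)
14 | (2Z,4R,5E)-4-(5-bromo-2-methoxybenzyl)-3,5-dimethylocta-2,5,7-trien-1-ol | C=C/C=C(C)/[C@@H](Cc1cc(Br)ccc1OC)/C(C)=C\CO | intermediate
15 | (2Z,4R,5E)-1-bromo-4-(5-bromo-2-methoxybenzyl)-3,5-dimethylocta-2,5,7-triene | C=C/C=C(C)/[C@@H](Cc1cc(Br)ccc1OC)/C(C)=C\CBr | intermediate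
16 | 5-bromo-2-methylpent-2-ene | CC(C)=CCCBr | starting material
17 | 3,3-diethoxyprop-1-yne | C#CC(OCC)OCC | starting material
18 | (4-methylpent-3-en-1-yl)magnesium bromide | CC(C)=CCC[Mg]Br | intermediate (not isolated)
19 | (4-methylpent-3-en-1-yl)copper | CC(C)=CCC[Cu] | intermediate (not isolated)
20 | (E)-[3,3-diethoxy-2-(4-methylpent-3-en-1-yl)prop-1-en-1-yl]copper (copper cis to the pentenyl chain) | [Cu]/C=C(\CCC=C(C)C)C(OCC)OCC | intermediate (not isolated)
21 | (2E,5Z,7S,8E)-7-(5-bromo-2-methoxybenzyl)-1,1-diethoxy-6,8-dimethyl-2-(4-methylpent-3-en-1-yl)undeca-2,5,8,10-tetraene | CCOC(OCC)/C(CCC=C(C)C)=C/C/C=C(C)\[C@H](Cc1cc(Br)ccc1OC)/C(C)=C/C=C | intermediate (not isolated)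
22 | (2E,5Z,7S,8E)-7-(5-bromo-2-methoxybenzyl)-6,8-dimethyl-2-(4-methylpent-3-en-1-yl)undeca-2,5,8,10-tetraenal | O=C/C(CCC=C(C)C)=C/C/C=C(C)\[C@H](Cc1cc(Br)ccc1OC)/C(C)=C/C=C | intermediate
23 | (1R,4aR,5S,8aR)-5-(5-bromo-2-methoxybenzyl)-4a,6-dimethyl-1-(4-methylpent-3-en-1-yl)-1,2,4a,5,8,8a-hexahydronaphthalene-1-carbaldehyde (trans-fused) | CC(C)=CCC[C@@]1(C=O)CC=C[C@]2(C)[C@@H](Cc3cc(Br)ccc3OC)C(C)=CC[C@@H]12 | intermediate
24 | hydrazone of aldehyde 23 | CC(C)=CCC[C@@]1(C=NN)CC=C[C@]2(C)[C@@H](Cc3cc(Br)ccc3OC)C(C)=CC[C@@H]12 | intermediate (not isolated)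
25 | 4-bromo-1-methoxy-2-{[(1S,4aS,5S,8aS)-2,5,8a-trimethyl-5-(4-methylpent-3-en-1-yl)-1,4,4a,5,6,8a-hexahydronaphthalen-1-yl]methyl}benzene | CC(C)=CCC[C@@]1(C)CC=C[C@]2(C)[C@@H](Cc3cc(Br)ccc3OC)C(C)=CC[C@@H]12 | intermediate
26 | 4-bromo-1-methoxy-2-{[(1S,4aS,5R,8aS)-2,5,8a-trimethyl-5-(4-methylpent-3-en-1-yl)-1,4,4a,5,6,7,8,8a-octahydronaphthalen-1-yl]methyl}benzene | CC(C)=CCC[C@@]1(C)CCC[C@]2(C)[C@@H](Cc3cc(Br)ccc3OC)C(C)=CC[C@@H]12 | intermediate
27 | aryllithium from 26 (lithium in place of bromine) | CC(C)=CCC[C@@]1(C)CCC[C@]2(C)[C@@H](Cc3cc([Li])ccc3OC)C(C)=CC[C@@H]12 | intermediate (not isolated)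
28 | 4-methoxy-3-{[(1S,4aS,5R,8aS)-2,5,8a-trimethyl-5-(4-methylpent-3-en-1-yl)-1,4,4a,5,6,7,8,8a-octahydronaphthalen-1-yl]methyl}benzoic acid | CC(C)=CCC[C@@]1(C)CCC[C@]2(C)[C@@H](Cc3cc(C(=O)O)ccc3OC)C(C)=CC[C@@H]12 | intermediate
29 | jaspic acid: 4-hydroxy-3-{[(1S,4aS,5R,8aS)-2,5,8a-trimethyl-5-(4-methylpent-3-en-1-yl)-1,4,4a,5,6,7,8,8a-octahydronaphthalen-1-yl]methyl}benzoic acid | CC(C)=CCC[C@@]1(C)CCC[C@]2(C)[C@@H](Cc3cc(C(=O)O)ccc3O)C(C)=CC[C@@H]12 | target

**Step count.** Total: 14 steps. Longest linear sequence: 14 steps (1 → 29).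

**Steps most likely to fail**

Step 10 (cycloaddition). The diene reaches its s-cis form only against the inside methyl group, so the cycloaddition may be slow enough for Lewis acid-promoted carbonyl-ene cyclisation of the formyl group onto the side-chain alkene to compete. π-Facial discrimination by C9 or endo selectivity may also be incomplete. The fallback sets out from diethyl acetal 21, which is isolated by omitting the acid treatment at the end of step 9. Ionisation of the acetal with catalytic TMSOTf in CH2Cl2 at −78 °C makes the dienophile cationic with no free carbonyl group present (ionic Diels–Alder reaction of the Gassman type, known to tolerate hindered termini at low temperature). This should give the cycloadduct diethyl acetal F1. Aqueous oxalic acid in THF then hydrolyses it and the route is rejoined at aldehyde 23.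

Step 9 (three-component assembly). Carbocupration may run in the linear instead of the branched sense, the allylation may go SN2′, or the Z geometry of the allylic bromide may be lost. The fallback sets out from bromide 15 and returns at tetraenal 22. Stille coupling of 15 with commercial (E)-3-(tributylstannyl)prop-2-en-1-ol (Pd2(dba)3, AsPh3, THF) should give (2E,5Z,7S,8E)-7-(5-bromo-2-methoxybenzyl)-6,8-dimethylundeca-2,5,8,10-tetraen-1-ol F2. MnO2 oxidation gives (2E,5Z,7S,8E)-7-(5-bromo-2-methoxybenzyl)-6,8-dimethylundeca-2,5,8,10-tetraenal F3. α-Iodination (I2, DMAP, K2CO3, THF/H2O) gives (2Z,5Z,7S,8E)-7-(5-bromo-2-methoxybenzyl)-2-iodo-6,8-dimethylundeca-2,5,8,10-tetraenal F4. Negishi coupling (PdCl2(dppf), THF) with (4-methylpent-3-en-1-yl)zinc bromide F5, made from Grignard reagent 18 and ZnCl2, replaces iodine by the side chain with retention and gives 22.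

Step 12 (hydrogenation). Uptake at the C1=C2 bond next to the quaternary C10 may be slow, and the side-chain alkene may be over-reduced. The fallback sets out from 25 and returns at 26 without any new compound (entry F0). It replaces metal-catalysed hydrogenation by metal-free hydrogen transfer from diimide (2-nitrobenzenesulfonohydrazide, Et3N, CH2Cl2, rt). This is a concerted syn addition whose rate drops steeply from di- to trisubstituted alkenes and which can be dosed in portions.

Further compounds
F1 | step 10 | (1R,4aR,5S,8aR)-5-(5-bromo-2-methoxybenzyl)-1-(diethoxymethyl)-4a,6-dimethyl-1-(4-methylpent-3-en-1-yl)-1,2,4a,5,8,8a-hexahydronaphthalene | CC(C)=CCC[C@@]1(C(OCC)OCC)CC=C[C@]2(C)[C@@H](Cc3cc(Br)ccc3OC)C(C)=CC[C@@H]12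
F2 | step 9 | (2E,5Z,7S,8E)-7-(5-bromo-2-methoxybenzyl)-6,8-dimethylundeca-2,5,8,10-tetraen-1-ol | OC/C=C/C/C=C(C)\[C@H](Cc1cc(Br)ccc1OC)/C(C)=C/C=C
F3 | step 9 | (2E,5Z,7S,8E)-7-(5-bromo-2-methoxybenzyl)-6,8-dimethylundeca-2,5,8,10-tetraenal | O=C/C=C/C/C=C(C)\[C@H](Cc1cc(Br)ccc1OC)/C(C)=C/C=C
F4 | step 9 | (2Z,5Z,7S,8E)-7-(5-bromo-2-methoxybenzyl)-2-iodo-6,8-dimethylundeca-2,5,8,10-tetraenal | O=C/C(I)=C/C/C=C(C)\[C@H](Cc1cc(Br)ccc1OC)/C(C)=C/C=C
F5 | step 9 | (4-methylpent-3-en-1-yl)zinc bromide | CC(C)=CCC[Zn]Br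
F0 | step 12 | none | none
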